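The data were computed from invented constants; the scatter is artificial.

The ratio of c_G between the north and west runs is 2.21, yet at 4.00 min the two read Z of 28 % and 27 %. On logarithms, such pairs become one number per setting. Let w be the natural logarithm of charged G over G left, the exposure of a pseudo-first-order decay, with reacted G read as Z. A setting's log slope is the change of log w per change of log setting, and read as a power law, an error of some factor in that setting reaches w as the factor raised to the slope.

| setting | west | north | north-east | flask |
|---|---|---|---|---|
| G | 0.034 M | 0.075 M | 0.050 M | 0.050 M |
| Q | 22 mM (held) | 22 mM (held) | 22 mM (held) | 22 mM (held) |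
| E | 0.10 mM | 0.10 mM | 0.15 mM | 0.10 mM |
| remark | run made earlier | run made earlier | run made earlier |  |
| time |  |  |  | 6.0 min |

- west (time / min: Z / %): 0.833: 9; 2.00: 20; 2.50: 19; 4.00: 27
- north (time / min: Z / %): 0.417: 3; 1.33: 12; 2.50: 20; 4.00: 28
- north-east (time / min: Z / %): 0.833: 9; 2.00: 20; 2.50: 23; 4.00: 32

(readings scatter by 1.5 percentage points)

- the numbers in the tables scatter with a standard deviation of 1.5 percentage points
- at the start none of Q is in solution
- X is what Q becomes in solution

- Z at 6.0 min, in percent of the G charged
- concentration of X in solution at 6.0 min, in percent of saturation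

c_Q is 22 mM in the flask as in the runs, so it needs no slope. For c_G the slope is 0.0542. For c_E, the north-east run against the mean w of west and north at 4.00 min gives the log slope of E, 0.448, below one. For time, the same mean from 2.50 min to 4.00 min gives 0.838, steeper than for E, so the clock must be known best. The c_G slope is less than both, so c_G can be rough. The north and west readings of Z in percent at 4.00 min stand level within their scatter, so c_X in the flask at 6.0 min is reckoned near its saturation value of 22 mM.

Now the number. West and north give w = 0.322 at the flask's c_E. Carried to 6.0 min along the time slope, this becomes 0.452, so this reckoning puts Z at 36.3 %, an estimate from readings that scatter by 1.5 percentage points. The forecast gives Z at 37 %, above this reckoning, and X at 90 % of saturation: “X sits near saturation, though this is inferred only indirectly”.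

The flask gives Z 36.4 % against the reckoned 36.3 %, and X at 99.2 % of saturation, while at 6.00 min E holds 32.9 % of the catalyst charged and D 67.1 %.

    2 E ⇌ D (K = 31000 L mol⁻¹, k = 159 L mol⁻¹ s⁻¹)
    G + X + E → E + Z (k = 1560 L² mol⁻² s⁻¹)
    Q ⇌ X, rate k3*(csat - [X]) (kL = 0.217 s⁻¹)

From that Z, w is 0.452. The slope of E carries it to c_E = 0.134 mM and Z 40.3 %, where the flask has moved 5 points. For the neighbour flask with 2.5 × 10⁻⁴ M of E, the slope gives Z 49.4 %; computed, it reaches 52.6 %.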